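## The problem

Compound 41 is built from two trans-2,3-diaryl-2,3-dihydrobenzofurans joined by the C2–C7' bond, with nine free phenols. Unit 1 (O1, C2, C3 on ring A) carries an (E)-4-hydroxystyryl group at C4 and a 3,5-dihydroxyphenyl group at C3; unit 2 (O1', C2', C3' on ring C) carries a 2,4-dihydroxyphenyl group at C2' and a 3,5-dihydroxyphenyl group at C3'. The four stereocentres (all S) form two trans pairs. Within a pair, the oxygen-bearing carbon (C2 or C2') is a benzylic ether next to an ortho,para-dioxygenated aryl group, so it can be set and reset under thermodynamic control by its neighbour (C3 or C3'). Ring C lies between the pairs, so neither pair can direct the other, and C3' and C3 each need their own source of chirality. Ring C is the constitutional difficulty: oxygen at C4', carbon at C3a', oxygen at C7a' and carbon at C7' on four adjacent positions, where the two oxygens must be told apart and C7' addressed in preference to C5'. The same benzylic ethers are the fragile points: acid can epimerise C2 and C2' and, in unit 2, re-close the furan on the C4' oxygen; acid also drives the 3,5-dihydroxyphenyl ring at C3 onto the neighbouring stilbene, and the polyphenol is air-sensitive in base. Ring C can be made de novo because the sequence C4'(OH)–C3a'(C)–C7a'(O)–C7'(X)–C6'(H)–C5'(H) is the one laid down when a vinylketene O=C=C(X)–CH=CH2 combines with an ynol ether: the carbonyl carbon becomes C4', the alkyne carbons C3a' and C7a', and the ketene α-carbon C7'.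

## Retrosynthesis

**Phenol protection and stilbene (41 ⇒ 40 ⇒ 38 + 39 ⇒ 37 ⇒ 36).** The nine O–acetyl bonds of 40, the C4–vinyl bond (to bromide 38 and styrene 39) and the eight O–methyl bonds of 36 are cut in that order. Making the stilbene first on the methyl ether series would be two steps shorter. It would, however, end with a Lewis-acid demethylation on a 4-styryl-3-(3,5-dioxyphenyl)dihydrobenzofuran, where a protonated stilbene is attacked by the C3 aryl ring in a seven-membered closure. The methyl groups are therefore removed from 36, which has no alkene, and acetates carry the phenols through the coupling and come off by mild methanolysis. The forward Heck reaction must accept an aryl bromide with one ortho substituent.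

**Unit 1 (36 ⇒ 27 + 33).** C2–C3 and O1–C2 are cut together, giving the ring C benzylsulfonium salt 27 (ylide 34) and the ring A sulfone 33 (quinone methide 35). Cutting only O1–C2, as in unit 2, would need a chiral diarylmethyl nucleophile added to aldehyde 24 with no handle on C3. Cutting C2–C7' would need a configurationally labile α,α-diaryl aldehyde. The double cut halves the molecule and leaves a racemic ring A piece that becomes achiral as 35. The forward step must fix the face of the ylide carbon (through the chiral sulfide held in 27) and pass it to C3 through trans-selective addition.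

**One-carbon handle (27 ⇒ 25 ⇒ 22).** The C7'–CH2 bond is cut back to the aryl bromide 22. The bromine at C7' is the point of the ring C construction: bromine–lithium exchange, formylation and reduction give 25, and the sulfide is attached through the benzylic bromide.

**Furan of unit 2 (22 ⇒ 21 ⇒ 20 ⇒ 19).** O1'–C2' is cut. Ionisation of the C2' carbinol next to the 2,4-dimethoxyphenyl group and capture by the C7a' oxygen closes the ring trans under control of C3'. This requires that only the C7a' oxygen be free. Phenol 19 already has its two ring C oxygens differentiated (free OH at C4', silyl ether at C7a'), so methylation to 20 and desilylation to 21 suffice.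

**Ring C (19 ⇒ 11 + 15).** C4'–C3a', C7a'–C7' and C4'–C5' are cut, giving the siloxyalkyne 11 and 2-bromocyclobutenone 15 (the source of bromo(vinyl)ketene 16). The neighbouring cut, lithiation of a resorcinol diether between its oxygens, also makes C3a'–C3' but leaves the oxygens alike. It would also leave C7' to be halogenated in competition with C5' and with two dimethoxyphenyl rings. In the benzannulation each substituent of ring C comes from a defined carbon of an open-chain partner. The forward reaction must give one regiochemistry of (2+2) addition and leave C3' intact.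

**Siloxyalkyne (11 ⇒ 8 ⇒ 7 ⇒ 4 + 5; 4 ⇒ 3 ⇒ 1).** The O–C(sp) bond is cut to the terminal alkyne 8, and the C2'–C3' bond to mesylate 4 and aldehyde 5. The propargylic stereocentre C3' derives, with inversion, from the carbinol of 3, which catalytic alkynylation of aldehyde 1 supplies. The C2' configuration of 7 is erased later, so only C3' has to be clean.

**Small fragments.** Enone 15 comes from 13 and 12 by elimination and bromination–elimination. Sulfone 33 comes from benzhydrol 32, made from salicylaldehyde 30 and Grignard reagent 31; both derive from bromide 28, 30 by way of aldehyde 29.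

## Roads not taken

**Alternative 1:** The cut is C2'–C3' of unit 2. The diaryldiazomethane A1 is decomposed by Rh2(S-PTAD)4, and the carbene at C3' inserts into the benzylic C–H bond of the 2,4-dimethoxybenzyl ether to give the cis-dihydrobenzofuran A2.
- Merits: C3' is set by a catalyst in the ring-forming step. Ring C is bought as an arene. After acid epimerisation at C2' and unmasking of the dioxolane, A2 would give aldehyde 24 in some two to three steps fewer than the chosen route needs.
- Weak points: the carbene carbon sits between two ortho oxygens, so the parent ketone is a doubly ortho-substituted benzophenone whose hydrazone is hard to form. The methoxy C–H bonds on the other side are also within five-membered reach. The C3a'–C3' bond must first be made by lithiation next to a benzyl ether prone to Wittig rearrangement.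
- Comparison: in step count and in direct catalyst control of C3', this road is better. The chosen plan sets against it an unhindered open-chain origin for C3', a ring C born with differentiated oxygens, and a C7' bromine that serves both aryllithium and coupling chemistry. Alternative 1 also leaves unit 1 unaddressed.

**Alternative 2:** The cuts are C2–C7' and C3–aryl of unit 1. Aryllithium 23 adds to the ring A alkenylboronate A3. Zerovalent palladium from Pd(OAc)2 and MandyPhos, with aryl triflate A4, then triggers migration of ring C from boron to C2 while the aryl group is delivered to C3, giving boronate A5.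
- Merits: three components are joined in one step, C3 is set directly by the catalyst, and the stilbene is already in place, so no late Heck step is needed.
- Weak points: A3 is an internal, aryl-substituted alkenylboronate with two ortho substituents, a hindered alkene for palladium to bind. It also holds a second, more accessible styrene double bond open to Heck arylation. The valuable fragment 23 is the migrating group. A5 is a benzylic boronate liable to protodeboronation. Because the stilbene is present from the start, the demethylation must be done in its presence.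
- Comparison: this is a way to build unit 1 and could replace step 17, with more direct control of C3 than a sulfur ylide gives. It is not a route to ring C and draws on 22 from the chosen plan. The chosen plan sets against it a union that keeps the C4 bromine, which allows demethylation before the stilbene exists.

**Alternative 3:** The cuts are C2–C3 and O1–C2 of unit 1. Base releases a ring A quinone methide from a sulfone such as 33 and a ylide from a ring C benzylsulfonium salt such as 27; addition and displacement of the sulfide give A6, which is compound 36.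
- Merits: fully convergent, trans-selective, tolerant of the aryl bromide, and the sulfide is recovered.
- Weak points: C3 is controlled only indirectly, through the relative topicity of the addition, and the ylide is semi-stabilised and bulky.
- Comparison: for unit 1 this road is as good as anything found, and it is adopted as step 17. As a plan it leaves open where the ring C benzyl fragment comes from. Taken from a resorcinol arene, that fragment needs the C3a'–C3' bond made between two oxygens, the oxygens differentiated and C7' functionalised selectively. The benzannulation settles these three selectivity problems in one step.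

Key step: step 8

**Remarks on the chemistry.**
- 3-Bromocyclobutan-1-one (12) is taken as a purchased material.
- (2S,5S)-2,5-Dimethylthiolane is a known, recoverable reagent, made from commercial (2R,5R)-hexane-2,5-diol through the dimesylate and Na2S with double inversion; its preparation is not counted.
- Unprimed and primed locants refer to units 1 and 2 in all intermediates.
- The facial sense of two reagents is assigned by analogy and not derived for these substrates: the ProPhenol ligand in step 1 and the thiolane in step 12. In each case the enantiomeric reagent is the remedy.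

## Steps

Step 1
Reactants: 1 3,5-dimethoxybenzaldehyde
Product: 3 (S)-1-(3,5-dimethoxyphenyl)prop-2-yn-1-ol, via silylated alkynol 2 (not isolated)
Conditions: TMS-acetylene, Me2Zn, (S,S)-ProPhenol (10 mol %), Ph3PO (20 mol %), toluene, 4 °C; then K2CO3, MeOH, rt
Reagents that add atoms: ethynyltrimethylsilane, C#C[Si](C)(C)C
Why: Catalytic asymmetric alkynylation: the zinc acetylide adds to the aldehyde inside the dinuclear zinc–ProPhenol pocket, Si-face attack giving (R)-2, and methanolysis of the C–Si bond frees the terminal alkyne. The sense follows the accepted model for aryl aldehydes; the (R,R)-ligand is used if this aldehyde departs from it.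

Step 2
Reactants: 3 (S)-1-(3,5-dimethoxyphenyl)prop-2-yn-1-ol
Product: 4 (S)-1-(3,5-dimethoxyphenyl)prop-2-yn-1-yl methanesulfonate
Conditions: MsCl, Et3N, CH2Cl2, −78 °C; used crude at once
Reagents that add atoms: methanesulfonyl chloride, CS(=O)(=O)Cl
Why: Sulfonylation at oxygen leaves the stereocentre untouched. The meta-methoxy groups do not stabilise a benzylic cation, so the mesylate should survive cold work-up and immediate use.

Step 3
Reactants: 4 (S)-1-(3,5-dimethoxyphenyl)prop-2-yn-1-yl methanesulfonate; 5 2,4-dimethoxybenzaldehyde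
Product: 7 (1S,2R)-1-(2,4-dimethoxyphenyl)-2-(3,5-dimethoxyphenyl)but-3-yn-1-ol, via allenylindium 6 (not isolated)
Conditions: PdCl2(dppf) (5 mol %), InI (1.5 equiv), THF/HMPA (3:1), rt
Reagents that add atoms: none
Why: Zerovalent palladium formed in situ displaces the mesylate in an anti SN2' sense; InI converts the allenylpalladium into allenylindium 6, which adds to the aldehyde through a closed six-membered transition state (SE2'). The net result is inversion at C3' and an anti C2'/C3' relationship. The C2' configuration is erased in step 10, so only C3' has to be transferred cleanly.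

Step 4
Reactants: 7 (1S,2R)-1-(2,4-dimethoxyphenyl)-2-(3,5-dimethoxyphenyl)but-3-yn-1-ol
Product: 8 tert-butyl{[(1S,2R)-1-(2,4-dimethoxyphenyl)-2-(3,5-dimethoxyphenyl)but-3-yn-1-yl]oxy}dimethylsilane
Conditions: TBSOTf, 2,6-lutidine, CH2Cl2, −78 to 0 °C
Reagents that add atoms: tert-butyldimethylsilyl trifluoromethanesulfonate, CC(C)(C)[Si](C)(C)OS(=O)(=O)C(F)(F)F
Why: Standard silylation of a hindered secondary alcohol. The ether keeps the hydroxyl away from the bases of step 5 and from the ketene of step 8.

Step 5
Reactants: 8 tert-butyl{[(1S,2R)-1-(2,4-dimethoxyphenyl)-2-(3,5-dimethoxyphenyl)but-3-yn-1-yl]oxy}dimethylsilane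
Product: 11 (3S,4S)-4-(tert-butyldimethylsilyloxy)-4-(2,4-dimethoxyphenyl)-3-(3,5-dimethoxyphenyl)-1-(triisopropylsilyloxy)but-1-yne, via lithium acetylide 9 (not isolated), via lithium ynolate 10 (not isolated)
Conditions: n-BuLi, THF, −78 °C; LiOOt-Bu (from t-BuOOH and LiN(SiMe3)2), −78 to 0 °C; TIPSOTf, −78 to 0 °C
Reagents that add atoms: lithium tert-butyl peroxide, CC(C)(C)OO[Li]; triisopropylsilyl trifluoromethanesulfonate, CC(C)[Si](C(C)C)(C(C)C)OS(=O)(=O)C(F)(F)F
Why: Oxidation of a lithium acetylide by lithium tert-butyl peroxide gives the ynolate, which the bulky silyl triflate captures on oxygen. The C3' hydrogen is not removed because the substrate is already an anion. The descriptor at C3' changes only because the silyloxy group raises the priority of the alkyne.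

Step 6
Reactants: 12 3-bromocyclobutan-1-one
Product: 13 cyclobut-2-en-1-one
Conditions: n-Bu3N, rt; vacuum transfer into a −78 °C trap
Reagents that add atoms: none
Why: E1cB dehydrobromination. The volatile enone is distilled away from the ammonium salt and kept cold in solution.

Step 7
Reactants: 13 cyclobut-2-en-1-one
Product: 15 2-bromocyclobut-2-en-1-one, via dibromoketone 14 (not isolated)
Conditions: Br2, CH2Cl2, −78 °C; Et3N, −78 to 0 °C; kept as a cold solution
Reagents that add atoms: bromine, BrBr
Why: Anti addition of bromine followed by E1cB loss of HBr through the more acidic C2 hydrogen, the usual route to 2-bromoenones.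

Step 8
Reactants: 11 (3S,4S)-4-(tert-butyldimethylsilyloxy)-4-(2,4-dimethoxyphenyl)-3-(3,5-dimethoxyphenyl)-1-(triisopropylsilyloxy)but-1-yne; 15 2-bromocyclobut-2-en-1-one
Product: 19 4-bromo-2-[(1S,2S)-2-(tert-butyldimethylsilyloxy)-2-(2,4-dimethoxyphenyl)-1-(3,5-dimethoxyphenyl)ethyl]-3-(triisopropylsilyloxy)phenol, via bromo(vinyl)ketene 16 (not isolated), via vinylcyclobutenone 17 (not isolated), via dienylketene 18 (not isolated)
Conditions: toluene, 80 °C, then 110 °C; 15 (2 equiv) added in portions to hot 11
Reagents that add atoms: none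
Why: Heat opens 15 by four-electron conrotatory cleavage of its C1–C4 bond to bromo(vinyl)ketene 16. The ynol ether adds across the ketene C=C in a (2+2) cycloaddition oriented by polarity: the nucleophilic alkyne carbon carrying C3' bonds to the ketene carbonyl carbon (C4'–C3a') and the silyloxy carbon bonds to the brominated α-carbon (C7a'–C7'), giving 17. A second four-electron opening turns 17 into dienylketene 18, whose six-electron disrotatory electrocyclisation forms C4'–C5' and closes the six-membered ring C; enolisation of the cyclohexadienone gives phenol 19. The closest known reaction type is the Danheiser benzannulation of cyclobutenone-derived vinylketenes with triisopropylsilyloxyalkynes, which gives resorcinol monosilyl ethers of this pattern. No stereocentre is created: the quaternary carbon of 17 forms as a mixture and vanishes on aromatisation, and reversible opening of 17 lets both epimers drain through the (Z)-isomer of 18 that can close. The step needs regioselectivity, secured by the oxygen-induced polarisation of the alkyne against the ketene carbonyl, and preference for the alkyne over ketene self-reaction, served by slow addition of 15. C3' and C2' are spectators because the medium is neutral and aprotic, the carbinol is silylated, and the triisopropylsilyl group is too large to shift from oxygen to carbon at these temperatures.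

Step 9
Reactants: 19 4-bromo-2-[(1S,2S)-2-(tert-butyldimethylsilyloxy)-2-(2,4-dimethoxyphenyl)-1-(3,5-dimethoxyphenyl)ethyl]-3-(triisopropylsilyloxy)phenol
Product: 20 {6-bromo-2-[(1S,2S)-2-(tert-butyldimethylsilyloxy)-2-(2,4-dimethoxyphenyl)-1-(3,5-dimethoxyphenyl)ethyl]-3-methoxyphenoxy}triisopropylsilane
Conditions: MeI, K2CO3, acetone, 40 °C
Reagents that add atoms: iodomethane, CI
Why: Williamson methylation of the only free phenol (C4'). The silyl ether is meta to it and cannot migrate, so the two ring C oxygens stay differentiated.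

Step 10
Reactants: 20 {6-bromo-2-[(1S,2S)-2-(tert-butyldimethylsilyloxy)-2-(2,4-dimethoxyphenyl)-1-(3,5-dimethoxyphenyl)ethyl]-3-methoxyphenoxy}triisopropylsilane
Product: 22 (2S,3S)-7-bromo-2-(2,4-dimethoxyphenyl)-3-(3,5-dimethoxyphenyl)-4-methoxy-2,3-dihydro-1-benzofuran, via phenol alcohol 21 (not isolated)
Conditions: TBAF, THF, 0 °C to rt; work-up; TsOH·H2O (10 mol %), CH2Cl2, 0 °C to rt
Reagents that add atoms: none
Why: Fluoride removes both silyl groups; acid ionises the C2' carbinol of 21 to a cation stabilised by the 2,4-dimethoxyphenyl group, which the only free phenol (at C7a') captures in a 5-exo closure. The trans ring is expected because the benzylic ether can re-ionise, so the untouched C3' sets C2' under thermodynamic control.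

Step 11
Reactants: 22 (2S,3S)-7-bromo-2-(2,4-dimethoxyphenyl)-3-(3,5-dimethoxyphenyl)-4-methoxy-2,3-dihydro-1-benzofuran
Product: 25 [(2S,3S)-2-(2,4-dimethoxyphenyl)-3-(3,5-dimethoxyphenyl)-4-methoxy-2,3-dihydro-1-benzofuran-7-yl]methanol, via aryllithium 23 (not isolated), via aldehyde 24 (not isolated)
Conditions: n-BuLi, THF, −78 °C; DMF, −78 to 0 °C; MeOH, NaBH4, 0 °C
Reagents that add atoms: N,N-dimethylformamide, CN(C)C=O
Why: Bromine–lithium exchange outruns deprotonation at −78 °C and the aryllithium is stabilised by the adjacent ring oxygen. Formylation and hydride reduction in the same flask install the one-carbon handle.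

Step 12
Reactants: 25 [(2S,3S)-2-(2,4-dimethoxyphenyl)-3-(3,5-dimethoxyphenyl)-4-methoxy-2,3-dihydro-1-benzofuran-7-yl]methanol
Product: 27 (2S,5S)-1-{[(2S,3S)-2-(2,4-dimethoxyphenyl)-3-(3,5-dimethoxyphenyl)-4-methoxy-2,3-dihydro-1-benzofuran-7-yl]methyl}-2,5-dimethylthiolan-1-ium tetrafluoroborate, via benzylic bromide 26 (not isolated)
Conditions: CBr4, PPh3, CH2Cl2, 0 °C; then (2S,5S)-2,5-dimethylthiolane, NaBF4, CH2Cl2/H2O, rt
Reagents that add atoms: (2S,5S)-2,5-dimethylthiolane, C[C@H]1CC[C@H](C)S1; sodium tetrafluoroborate, [Na+].F[B-](F)(F)F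
Why: Appel bromination under neutral conditions spares the acid-labile C2'–O1' ether; the electron-rich benzylic bromide alkylates the sulfide at once and anion exchange gives a stable salt. The C2-symmetric sulfide has equivalent lone pairs, so a single sulfonium salt forms.

Step 13
Reactants: 28 1-bromo-3,5-dimethoxybenzene
Product: 29 2-bromo-4,6-dimethoxybenzaldehyde
Conditions: POCl3, DMF, 0 to 90 °C; aq NaOAc
Reagents that add atoms: N,N-dimethylformamide, CN(C)C=O; water, O
Why: Vilsmeier–Haack formylation at the position para to one methoxy group and ortho to the other, which is less hindered than the position between the two methoxy groups.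

Step 14
Reactants: 29 2-bromo-4,6-dimethoxybenzaldehyde
Product: 30 2-bromo-6-hydroxy-4-methoxybenzaldehyde
Conditions: BCl3, CH2Cl2, −78 to 0 °C
Reagents that add atoms: none
Why: Chelation of boron between the aldehyde and the ortho methoxy oxygen directs cleavage to that methyl ether only.

Step 15
Reactants: 30 2-bromo-6-hydroxy-4-methoxybenzaldehyde; 28 1-bromo-3,5-dimethoxybenzene
Product: 32 3-bromo-2-[(3,5-dimethoxyphenyl)(hydroxy)methyl]-5-methoxyphenol (racemic), via Grignard reagent 31 (not isolated)
Conditions: 28, Mg, THF, reflux; then 30, 0 °C to rt (2.5 equiv of 31)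
Reagents that add atoms: none
Why: Grignard addition to the aldehyde after the first equivalent has deprotonated the phenol. The carbinol stereocentre is of no consequence because it is lost in the quinone methide.

Step 16
Reactants: 32 3-bromo-2-[(3,5-dimethoxyphenyl)(hydroxy)methyl]-5-methoxyphenol
Product: 33 3-bromo-2-[(3,5-dimethoxyphenyl)(4-methylbenzenesulfonyl)methyl]-5-methoxyphenol (racemic)
Conditions: p-TolSO2Na, HCO2H/H2O, rt
Reagents that add atoms: sodium 4-methylbenzenesulfinate, [Na+].[O-]S(=O)c1ccc(C)cc1
Why: Acid-promoted SN1 exchange of the benzhydrylic hydroxyl for sulfinate through the stabilised cation gives the usual precursor for base-triggered release of an ortho-quinone methide.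

Step 17
Reactants: 27 (2S,5S)-1-{[(2S,3S)-2-(2,4-dimethoxyphenyl)-3-(3,5-dimethoxyphenyl)-4-methoxy-2,3-dihydro-1-benzofuran-7-yl]methyl}-2,5-dimethylthiolan-1-ium tetrafluoroborate; 33 3-bromo-2-[(3,5-dimethoxyphenyl)(4-methylbenzenesulfonyl)methyl]-5-methoxyphenol
Product: 36 (2S,3S)-4-bromo-2-[(2S,3S)-2-(2,4-dimethoxyphenyl)-3-(3,5-dimethoxyphenyl)-4-methoxy-2,3-dihydro-1-benzofuran-7-yl]-3-(3,5-dimethoxyphenyl)-6-methoxy-2,3-dihydro-1-benzofuran, via sulfonium ylide 34 (not isolated), via quinone methide 35 (not isolated)
Conditions: Cs2CO3, CH2Cl2/MeCN, −20 °C to rt; 33 in excess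
Reagents that add atoms: none
Why: Base releases quinone methide 35 from 33 by loss of sulfinate and ylide 34 from 27; conjugate addition of the ylide carbon to the exocyclic carbon forms C2–C3, and the phenoxide displaces the sulfide with inversion in a 5-exo-tet closure ((4+1) annulation of a sulfur ylide, related to the Corey–Chaykovsky reaction). The C2-symmetric (2S,5S)-thiolane fixes the face of the ylide carbon, its hand chosen by analogy with epoxide formation from benzylides of this sulfide, and the anti addition that leads to the trans ring passes this on to C3. The cis isomer is removed by chromatography and not equilibrated, since acid would correct only C2.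

Step 18
Reactants: 36 (2S,3S)-4-bromo-2-[(2S,3S)-2-(2,4-dimethoxyphenyl)-3-(3,5-dimethoxyphenyl)-4-methoxy-2,3-dihydro-1-benzofuran-7-yl]-3-(3,5-dimethoxyphenyl)-6-methoxy-2,3-dihydro-1-benzofuran
Product: 37 (2S,3S)-4-bromo-2-[(2S,3S)-2-(2,4-dihydroxyphenyl)-3-(3,5-dihydroxyphenyl)-4-hydroxy-2,3-dihydro-1-benzofuran-7-yl]-3-(3,5-dihydroxyphenyl)-2,3-dihydro-1-benzofuran-6-ol
Conditions: BBr3 (excess), CH2Cl2, −78 to 0 °C; MeOH, H2O
Reagents that add atoms: none
Why: Lewis-acid cleavage of aryl methyl ethers, run before the stilbene exists so that no protonated styrene can be attacked by the C3 aryl ring. It is kept cold because the boron-bound aryloxy groups that form are poorer donors than methoxy groups and so hold the benzylic C–O bonds better.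

Step 19
Reactants: 37 (2S,3S)-4-bromo-2-[(2S,3S)-2-(2,4-dihydroxyphenyl)-3-(3,5-dihydroxyphenyl)-4-hydroxy-2,3-dihydro-1-benzofuran-7-yl]-3-(3,5-dihydroxyphenyl)-2,3-dihydro-1-benzofuran-6-ol
Product: 38 octaacetate of 37
Conditions: Ac2O, pyridine, DMAP (cat.), rt
Reagents that add atoms: acetic anhydride, CC(=O)OC(C)=O
Why: Peracetylation of phenols. It makes the polyphenol soluble, stable to air and compatible with the palladium step.

Step 20
Reactants: 38 octaacetate of 37; 39 4-ethenylphenyl acetate
Product: 40 nonaacetate of 41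
Conditions: Pd2(dba)3 (2.5 mol %), P(t-Bu)3·HBF4, Cy2NMe, 1,4-dioxane, 90 °C
Reagents that add atoms: none
Why: Heck reaction: oxidative addition of the aryl bromide to zerovalent palladium bearing the bulky, electron-rich phosphine, insertion of the styrene at its terminal carbon and syn β-hydride elimination give the (E)-stilbene. The hindered amine base leaves the aryl acetates intact.

Step 21
Reactants: 40 nonaacetate of 41
Product: 41 (2S,3S)-2-[(2S,3S)-2-(2,4-dihydroxyphenyl)-3-(3,5-dihydroxyphenyl)-4-hydroxy-2,3-dihydro-1-benzofuran-7-yl]-3-(3,5-dihydroxyphenyl)-4-[(E)-2-(4-hydroxyphenyl)ethenyl]-2,3-dihydro-1-benzofuran-6-ol (CNP0397447.1)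
Conditions: K2CO3 (cat.), MeOH (degassed), 0 °C to rt; aq NH4Cl
Reagents that add atoms: none
Why: Base-catalysed transesterification removes all nine acetates without acid, so neither the stilbene nor the benzylic ethers meet cationic conditions. Air is excluded because the polyphenolate is oxidisable.

## Compound list

1 | 3,5-dimethoxybenzaldehyde | COc1cc(C=O)cc(OC)c1 | starting material
2 | (R)-1-(3,5-dimethoxyphenyl)-3-(trimethylsilyl)prop-2-yn-1-ol | C[Si](C)(C)C#C[C@H](O)c1cc(OC)cc(OC)c1 | intermediate (not isolated)
3 | (S)-1-(3,5-dimethoxyphenyl)prop-2-yn-1-ol | C#C[C@H](O)c1cc(OC)cc(OC)c1 | intermediate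
4 | (S)-1-(3,5-dimethoxyphenyl)prop-2-yn-1-yl methanesulfonate | C#C[C@H](OS(C)(=O)=O)c1cc(OC)cc(OC)c1 | intermediate
5 | 2,4-dimethoxybenzaldehyde | COc1ccc(C=O)c(OC)c1 | starting material
6 | (aS)-[3-(3,5-dimethoxyphenyl)propa-1,2-dien-1-yl](iodo)indium methanesulfonate | CS(=O)(=O)O[In](I)C([H])=[C@@]=C([H])c1cc(OC)cc(OC)c1 | intermediate (not isolated)
7 | (1S,2R)-1-(2,4-dimethoxyphenyl)-2-(3,5-dimethoxyphenyl)but-3-yn-1-ol | C#C[C@H](c1cc(OC)cc(OC)c1)[C@H](O)c1ccc(OC)cc1OC | intermediate
8 | tert-butyl{[(1S,2R)-1-(2,4-dimethoxyphenyl)-2-(3,5-dimethoxyphenyl)but-3-yn-1-yl]oxy}dimethylsilane | C#C[C@H](c1cc(OC)cc(OC)c1)[C@H](O[Si](C)(C)C(C)(C)C)c1ccc(OC)cc1OC | intermediate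
9 | lithium acetylide of 8 | [Li]C#C[C@H](c1cc(OC)cc(OC)c1)[C@H](O[Si](C)(C)C(C)(C)C)c1ccc(OC)cc1OC | intermediate (not isolated)
10 | lithium ynolate from 9 | [Li]OC#C[C@H](c1cc(OC)cc(OC)c1)[C@H](O[Si](C)(C)C(C)(C)C)c1ccc(OC)cc1OC | intermediate (not isolated)
11 | (3S,4S)-4-(tert-butyldimethylsilyloxy)-4-(2,4-dimethoxyphenyl)-3-(3,5-dimethoxyphenyl)-1-(triisopropylsilyloxy)but-1-yne | CC(C)[Si](C(C)C)(C(C)C)OC#C[C@H](c1cc(OC)cc(OC)c1)[C@H](O[Si](C)(C)C(C)(C)C)c1ccc(OC)cc1OC | intermediate
12 | 3-bromocyclobutan-1-one | O=C1CC(Br)C1 | starting material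
13 | cyclobut-2-en-1-one | O=C1CC=C1 | intermediate
14 | trans-2,3-dibromocyclobutan-1-one (racemic) | O=C1C[C@H](Br)[C@H]1Br | intermediate (not isolated)
15 | 2-bromocyclobut-2-en-1-one | O=C1CC=C1Br | intermediate
16 | 2-bromobuta-1,3-dien-1-one | O=C=C(Br)C=C | intermediate (not isolated)
17 | 4-bromo-2-[(1S,2S)-2-(tert-butyldimethylsilyloxy)-2-(2,4-dimethoxyphenyl)-1-(3,5-dimethoxyphenyl)ethyl]-4-ethenyl-3-(triisopropylsilyloxy)cyclobut-2-en-1-one (both C4 epimers) | O=C1C([C@H](c2cc(OC)cc(OC)c2)[C@H](O[Si](C)(C)C(C)(C)C)c2ccc(OC)cc2OC)=C(O[Si](C(C)C)(C(C)C)C(C)C)C1(Br)C=C | intermediate (not isolated)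
18 | (3Z)-4-bromo-2-[(1S,2S)-2-(tert-butyldimethylsilyloxy)-2-(2,4-dimethoxyphenyl)-1-(3,5-dimethoxyphenyl)ethyl]-3-(triisopropylsilyloxy)hexa-1,3,5-trien-1-one | O=C=C([C@H](c1cc(OC)cc(OC)c1)[C@H](O[Si](C)(C)C(C)(C)C)c1ccc(OC)cc1OC)/C(O[Si](C(C)C)(C(C)C)C(C)C)=C(/Br)C=C | intermediate (not isolated)
19 | 4-bromo-2-[(1S,2S)-2-(tert-butyldimethylsilyloxy)-2-(2,4-dimethoxyphenyl)-1-(3,5-dimethoxyphenyl)ethyl]-3-(triisopropylsilyloxy)phenol | Brc1ccc(O)c([C@H](c2cc(OC)cc(OC)c2)[C@H](O[Si](C)(C)C(C)(C)C)c2ccc(OC)cc2OC)c1O[Si](C(C)C)(C(C)C)C(C)C | intermediate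
20 | {6-bromo-2-[(1S,2S)-2-(tert-butyldimethylsilyloxy)-2-(2,4-dimethoxyphenyl)-1-(3,5-dimethoxyphenyl)ethyl]-3-methoxyphenoxy}triisopropylsilane | Brc1ccc(OC)c([C@H](c2cc(OC)cc(OC)c2)[C@H](O[Si](C)(C)C(C)(C)C)c2ccc(OC)cc2OC)c1O[Si](C(C)C)(C(C)C)C(C)C | intermediate
21 | 6-bromo-2-[(1S,2S)-2-(2,4-dimethoxyphenyl)-1-(3,5-dimethoxyphenyl)-2-hydroxyethyl]-3-methoxyphenol | Brc1ccc(OC)c([C@H](c2cc(OC)cc(OC)c2)[C@H](O)c2ccc(OC)cc2OC)c1O | intermediate (not isolated)
22 | (2S,3S)-7-bromo-2-(2,4-dimethoxyphenyl)-3-(3,5-dimethoxyphenyl)-4-methoxy-2,3-dihydro-1-benzofuran | Brc1ccc(OC)c2c1O[C@H](c1ccc(OC)cc1OC)[C@H]2c1cc(OC)cc(OC)c1 | intermediate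
23 | 7-lithio derivative of 22 | [Li]c1ccc(OC)c2c1O[C@H](c1ccc(OC)cc1OC)[C@H]2c1cc(OC)cc(OC)c1 | intermediate (not isolated)
24 | (2S,3S)-2-(2,4-dimethoxyphenyl)-3-(3,5-dimethoxyphenyl)-4-methoxy-2,3-dihydro-1-benzofuran-7-carbaldehyde | O=Cc1ccc(OC)c2c1O[C@H](c1ccc(OC)cc1OC)[C@H]2c1cc(OC)cc(OC)c1 | intermediate (not isolated)
25 | [(2S,3S)-2-(2,4-dimethoxyphenyl)-3-(3,5-dimethoxyphenyl)-4-methoxy-2,3-dihydro-1-benzofuran-7-yl]methanol | OCc1ccc(OC)c2c1O[C@H](c1ccc(OC)cc1OC)[C@H]2c1cc(OC)cc(OC)c1 | intermediate
26 | (2S,3S)-7-(bromomethyl)-2-(2,4-dimethoxyphenyl)-3-(3,5-dimethoxyphenyl)-4-methoxy-2,3-dihydro-1-benzofuran | BrCc1ccc(OC)c2c1O[C@H](c1ccc(OC)cc1OC)[C@H]2c1cc(OC)cc(OC)c1 | intermediate (not isolated)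
27 | (2S,5S)-1-{[(2S,3S)-2-(2,4-dimethoxyphenyl)-3-(3,5-dimethoxyphenyl)-4-methoxy-2,3-dihydro-1-benzofuran-7-yl]methyl}-2,5-dimethylthiolan-1-ium tetrafluoroborate | C[C@H]1CC[C@H](C)[S+]1Cc1ccc(OC)c2c1O[C@H](c1ccc(OC)cc1OC)[C@H]2c1cc(OC)cc(OC)c1.F[B-](F)(F)F | intermediate
28 | 1-bromo-3,5-dimethoxybenzene | COc1cc(Br)cc(OC)c1 | starting material
29 | 2-bromo-4,6-dimethoxybenzaldehyde | COc1cc(Br)c(C=O)c(OC)c1 | intermediate
30 | 2-bromo-6-hydroxy-4-methoxybenzaldehyde | COc1cc(O)c(C=O)c(Br)c1 | intermediate
31 | (3,5-dimethoxyphenyl)magnesium bromide | COc1cc([Mg]Br)cc(OC)c1 | intermediate (not isolated)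
32 | 3-bromo-2-[(3,5-dimethoxyphenyl)(hydroxy)methyl]-5-methoxyphenol (racemic) | COc1cc(O)c(C(O)c2cc(OC)cc(OC)c2)c(Br)c1 | intermediate
33 | 3-bromo-2-[(3,5-dimethoxyphenyl)(4-methylbenzenesulfonyl)methyl]-5-methoxyphenol (racemic) | COc1cc(O)c(C(c2cc(OC)cc(OC)c2)S(=O)(=O)c2ccc(C)cc2)c(Br)c1 | intermediate
34 | sulfonium ylide of 27 | C[C@H]1CC[C@H](C)[S+]1[CH-]c1ccc(OC)c2c1O[C@H](c1ccc(OC)cc1OC)[C@H]2c1cc(OC)cc(OC)c1 | intermediate (not isolated)
35 | 5-bromo-6-[(3,5-dimethoxyphenyl)methylidene]-3-methoxycyclohexa-2,4-dien-1-one | O=C1C=C(OC)C=C(Br)C1=Cc1cc(OC)cc(OC)c1 | intermediate (not isolated)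
36 | (2S,3S)-4-bromo-2-[(2S,3S)-2-(2,4-dimethoxyphenyl)-3-(3,5-dimethoxyphenyl)-4-methoxy-2,3-dihydro-1-benzofuran-7-yl]-3-(3,5-dimethoxyphenyl)-6-methoxy-2,3-dihydro-1-benzofuran | Brc1cc(OC)cc2c1[C@H](c1cc(OC)cc(OC)c1)[C@@H](c1ccc(OC)c3c1O[C@H](c1ccc(OC)cc1OC)[C@H]3c1cc(OC)cc(OC)c1)O2 | intermediate
37 | (2S,3S)-4-bromo-2-[(2S,3S)-2-(2,4-dihydroxyphenyl)-3-(3,5-dihydroxyphenyl)-4-hydroxy-2,3-dihydro-1-benzofuran-7-yl]-3-(3,5-dihydroxyphenyl)-2,3-dihydro-1-benzofuran-6-ol | Brc1cc(O)cc2c1[C@H](c1cc(O)cc(O)c1)[C@@H](c1ccc(O)c3c1O[C@H](c1ccc(O)cc1O)[C@H]3c1cc(O)cc(O)c1)O2 | intermediate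
38 | octaacetate of 37 | Brc1cc(OC(C)=O)cc2c1[C@H](c1cc(OC(C)=O)cc(OC(C)=O)c1)[C@@H](c1ccc(OC(C)=O)c3c1O[C@H](c1ccc(OC(C)=O)cc1OC(C)=O)[C@H]3c1cc(OC(C)=O)cc(OC(C)=O)c1)O2 | intermediate
39 | 4-ethenylphenyl acetate | CC(=O)Oc1ccc(C=C)cc1 | starting material
40 | nonaacetate of 41 | CC(=O)Oc1ccc(/C=C/c2cc(OC(C)=O)cc3c2[C@H](c2cc(OC(C)=O)cc(OC(C)=O)c2)[C@@H](c2ccc(OC(C)=O)c4c2O[C@H](c2ccc(OC(C)=O)cc2OC(C)=O)[C@H]4c2cc(OC(C)=O)cc(OC(C)=O)c2)O3)cc1 | intermediate
41 | (2S,3S)-2-[(2S,3S)-2-(2,4-dihydroxyphenyl)-3-(3,5-dihydroxyphenyl)-4-hydroxy-2,3-dihydro-1-benzofuran-7-yl]-3-(3,5-dihydroxyphenyl)-4-[(E)-2-(4-hydroxyphenyl)ethenyl]-2,3-dihydro-1-benzofuran-6-ol | Oc1ccc(/C=C/c2cc(O)cc3c2[C@H](c2cc(O)cc(O)c2)[C@@H](c2ccc(O)c4c2O[C@H](c2ccc(O)cc2O)[C@H]4c2cc(O)cc(O)c2)O3)cc1 | target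

## Step count and least certain steps

Total step count: 21. Longest linear sequence: 15 steps (steps 1–5, 8–12 and 17–21).

**Step 8 (key step).**
- What may go wrong: self-condensation of the strained bromo enone 15 or of ketene 16 may outrun cycloaddition to the hindered alkyne. Excess ketene may acylate the product phenol. The tertiary allylic bromide of 17 may ionise before ring opening. Prolonged heating may erode C3'.
- Fallback, from 11 back to 19: 2-bromobut-2-enoyl chloride F1 (either alkene isomer, from the commercial acid and oxalyl chloride) is added slowly with Et3N to 11 in toluene at room temperature. 1,4-Dehydrochlorination gives 16 without passing through 15, cycloadduct 17 forms in the cold, and the flask is then warmed to complete the electrocyclic cascade to 19.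

**Step 17.**
- What may go wrong: facial discrimination at the quinone methide may be incomplete. C3 is set only through the trans preference of the addition, so leakage gives the (2R,3R) form of unit 1. Rearrangement of the ylide and self-condensation of 35 compete.
- Fallback, from 25 back to 36: stereocontrol by the reagent is given up in favour of separation. Bromide 26 is quaternised with thiolane to the salt 1-{[(2S,3S)-2-(2,4-dimethoxyphenyl)-3-(3,5-dimethoxyphenyl)-4-methoxy-2,3-dihydro-1-benzofuran-7-yl]methyl}thiolan-1-ium tetrafluoroborate F2. Its union with 33 under the same base gives 36 together with its (2R,3R) unit 1 diastereomer F3. The two differ at two centres relative to the fixed unit 2 and are separated by chromatography; 36 rejoins the route.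

**Step 18.**
- What may go wrong: the Lewis acid may ionise the C2–O1 or C2'–O1' bond, with re-closure of unit 2 on the C4' oxygen (ring transposition) or epimerisation. Cleavage of eight ethers may be incomplete.
- Fallback, from 36 to 41: cationic conditions are avoided altogether. Bromide 36 is coupled with 4-methoxystyrene under the catalyst of step 20 to give the nonamethyl ether F4. Its methyl groups are then removed by SN2 attack of NaSEt in DMF at 130 °C, which is basic throughout and gives 41 directly.

**Step 3.**
- What may go wrong: the aryl-substituted allenylpalladium may racemise before transmetalation, and the benzylic propargylic mesylate may ionise; both erode C3'.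

## Further compounds

F1 | step 8 | 2-bromobut-2-enoyl chloride (either alkene isomer) | CC=C(Br)C(Cl)=O
F2 | step 17 | 1-{[(2S,3S)-2-(2,4-dimethoxyphenyl)-3-(3,5-dimethoxyphenyl)-4-methoxy-2,3-dihydro-1-benzofuran-7-yl]methyl}thiolan-1-ium tetrafluoroborate | C1CC[S+](C1)Cc1ccc(OC)c2c1O[C@H](c1ccc(OC)cc1OC)[C@H]2c1cc(OC)cc(OC)c1.F[B-](F)(F)F
F3 | step 17 | (2R,3R)-4-bromo-2-[(2S,3S)-2-(2,4-dimethoxyphenyl)-3-(3,5-dimethoxyphenyl)-4-methoxy-2,3-dihydro-1-benzofuran-7-yl]-3-(3,5-dimethoxyphenyl)-6-methoxy-2,3-dihydro-1-benzofuran | Brc1cc(OC)cc2c1[C@@H](c1cc(OC)cc(OC)c1)[C@H](c1ccc(OC)c3c1O[C@H](c1ccc(OC)cc1OC)[C@H]3c1cc(OC)cc(OC)c1)O2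
F4 | step 18 | nonamethyl ether of 41 | COc1ccc(/C=C/c2cc(OC)cc3c2[C@H](c2cc(OC)cc(OC)c2)[C@@H](c2ccc(OC)c4c2O[C@H](c2ccc(OC)cc2OC)[C@H]4c2cc(OC)cc(OC)c2)O3)cc1
A1 | alternative 1 | 2-{3-[diazo(3,5-dimethoxyphenyl)methyl]-2-[(2,4-dimethoxyphenyl)methoxy]-4-methoxyphenyl}-1,3-dioxolane | [N-]=[N+]=C(c1cc(OC)cc(OC)c1)c1c(OC)ccc(C2OCCO2)c1OCc1ccc(OC)cc1OC
A2 | alternative 1 | (2R,3S)-2-(2,4-dimethoxyphenyl)-3-(3,5-dimethoxyphenyl)-7-(1,3-dioxolan-2-yl)-4-methoxy-2,3-dihydro-1-benzofuran (cis) | O1CCOC1c1ccc(OC)c2c1O[C@@H](c1ccc(OC)cc1OC)[C@H]2c1cc(OC)cc(OC)c1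
A3 | alternative 2 | 2-[(E)-2-{2-methoxy... ring A}ethenyl] boronate: 2-[(E)-2-{4-methoxy-2-(methoxymethoxy)-6-[(E)-2-(4-methoxyphenyl)ethenyl]phenyl}ethenyl]-4,4,5,5-tetramethyl-1,3,2-dioxaborolane | COCOc1cc(OC)cc(/C=C/c2ccc(OC)cc2)c1/C=C/B1OC(C)(C)C(C)(C)O1
A4 | alternative 2 | 3,5-dimethoxyphenyl trifluoromethanesulfonate | COc1cc(OS(=O)(=O)C(F)(F)F)cc(OC)c1
A5 | alternative 2 | secondary pinacol boronate at C2 (C2 R, C3 S) carrying unit 2, ring A and the 3,5-dimethoxyphenyl group | COCOc1cc(OC)cc(/C=C/c2ccc(OC)cc2)c1[C@H](c1cc(OC)cc(OC)c1)[C@@H](B1OC(C)(C)C(C)(C)O1)c1ccc(OC)c2c1O[C@H](c1ccc(OC)cc1OC)[C@H]2c1cc(OC)cc(OC)c1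
A6 | alternative 3 | (2S,3S)-4-bromo-2-[(2S,3S)-2-(2,4-dimethoxyphenyl)-3-(3,5-dimethoxyphenyl)-4-methoxy-2,3-dihydro-1-benzofuran-7-yl]-3-(3,5-dimethoxyphenyl)-6-methoxy-2,3-dihydro-1-benzofuran (identical with 36) | Brc1cc(OC)cc2c1[C@H](c1cc(OC)cc(OC)c1)[C@@H](c1ccc(OC)c3c1O[C@H](c1ccc(OC)cc1OC)[C@H]3c1cc(OC)cc(OC)c1)O2
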